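**Retrosynthetic overview**
- Side chain last: C9–C11 comes from 1,2-addition of the C11–C16 organolithium to the C9 ketone of a bicyclic 11-nordrimenone, followed by oxidative 1,3-transposition, Li/NH3 reduction with enolate triflation, and triflate reduction (sets H-9 and the 7,8-alkene).
- Ring A (second ring) is closed by the C3–C4 bond: hydrogen-atom transfer to a C5 isopropenyl group gives a tertiary C4 radical, which adds to a C3 aldehyde; C2 is carried as a dimethyl ketal.
- Ring B (first ring) is bought as (S)-carvone; the C10 quaternary centre is built by two α′-alkylations (CH3, then a 2-methoxyallyl arm that becomes C1–C3).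
- Enabling feature: the gem-dimethyl quaternary carbon C4 of ring A lies between C5 of ring B and the C3 carbinol. C4 with its two methyls is the isopropenyl group of carvone plus one hydrogen atom, so C4 can be a tertiary radical and C3 an aldehyde carbon.

Key step: step 6

Remark: labdane numbering of the target is used for all intermediates (ring A: C1–C5, C10; ring B: C5–C10; side chain C11–C16; C17 on C8; C18/C19 on C4; C20 on C10).

Step 1
Reactants: 1 (S)-(+)-carvone
Product: 3 trans-6-methylcarvone (minor cis epimer carried along), via lithium dienolate of carvone 2 (not isolated)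
Conditions: LiN(iPr)2, THF, −78 °C; MeI, −78 → −20 °C
Reagents that add atoms: iodomethane, C[I]
Why: Kinetic α′-deprotonation of the enone at the future C10 and SN2 methylation of the cross-conjugated lithium dienolate (enolate alkylation); the new centre forms mainly trans to the isopropenyl group but is erased in step 3, so the epimer composition does not matter.

Step 2
Reactants: 4 2-methoxypropene
Product: 5 2-methoxyallyl bromide
Conditions: NBS, PhCF3, 0 °C → rt; filtrate used at once
Reagents that add atoms: N-bromosuccinimide, O=C1CCC(=O)N1Br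
Why: Electrophilic bromination of the enol ether gives an oxocarbenium ion that loses an allylic proton to the succinimide anion (net allylic bromination of an enol ether), which should give the labile acetonyl-equivalent allyl bromide for immediate use.

Step 3
Reactants: 3 trans-6-methylcarvone; 5 2-methoxyallyl bromide
Product: 7 (5R,6R)-6-(2-methoxyprop-2-en-1-yl)-2,6-dimethyl-5-(prop-1-en-2-yl)cyclohex-2-en-1-one, via lithium enolate of 6-methylcarvone 6 (not isolated)
Conditions: LiN(iPr)2, THF, −78 → 0 °C; then 5, DMPU, −78 °C → rt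
Reagents that add atoms: none
Why: Second enolate alkylation (SN2 on a reactive allylic bromide) of the fully substituted lithium enolate; the electrophile should enter on the face opposite the adjacent C5 isopropenyl group, so the arm ends trans and the methyl cis to it, which sets the C10 quaternary centre.

Step 4
Reactants: 7 the 2-methoxyallyl ketone
Product: 9 (5R,6R)-6-(3-hydroxy-2,2-dimethoxypropyl)-2,6-dimethyl-5-(prop-1-en-2-yl)cyclohex-2-en-1-one, via methoxy-oxirane 8 (not isolated)
Conditions: mCPBA (1.0 equiv), MeOH, −20 → 0 °C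
Reagents that add atoms: mCPBA, OOC(=O)c1cccc(Cl)c1; methanol, CO
Why: Prilezhaev epoxidation is chemoselective for the electron-rich enol ether (much faster than the isopropenyl group; the enone is inert), and the methoxy-oxirane is opened in situ by methanol at the acetal carbon to give the α-hydroxy dimethyl ketal; C2 is not stereogenic.

Step 5
Reactants: 9 the hydroxy ketal
Product: 10 (5R,6R)-6-(2,2-dimethoxy-3-oxopropyl)-2,6-dimethyl-5-(prop-1-en-2-yl)cyclohex-2-en-1-one
Conditions: Dess–Martin periodinane, pyridine, CH2Cl2, 0 °C → rt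
Reagents that add atoms: none
Why: Dess–Martin oxidation of the primary alcohol stops at the aldehyde, which has no α-hydrogen and therefore cannot enolise or epimerise.

Step 6
Reactants: 10 the seco-aldehyde
Product: 11 3-hydroxy-2,2-dimethoxy-11-nordrim-7-en-9-one (trans-decalin; 3-OH equatorial and cis to the C10 methyl; H-5 trans to the C10 methyl)
Conditions: Fe(acac)3 (30 mol %), PhSiH3 (2.5 equiv), EtOH, 60 °C, degassed
Reagents that add atoms: none
Why: An iron hydride formed from Fe(acac)3 and PhSiH3 transfers a hydrogen atom to the CH2 terminus of the isopropenyl group (Mukaiyama-type HAT, Markovnikov), which turns that carbon into the second C4 methyl and leaves a nucleophilic tertiary radical at C4; this radical adds to the electrophilic, non-enolisable α,α-dimethoxy aldehyde carbon C3, and the O-centred radical is reduced by divalent iron and protonated by ethanol. The closest known reaction types are the iron-hydride HAT cyclisation of alkene-tethered ketones and the iron-hydride reductive coupling of unactivated alkenes with aldehydes. Ring A closes in the 6-exo-trig mode (attack on the carbonyl carbon, oxygen exocyclic) through a chair in which the C10 arm and the C5 radical-bearing group are trans-diequatorial on ring B, so the trans ring fusion is inherited from C5 and C10 of 10. The new C3 stereocentre is controlled by that chair: the solvated, metal-bound oxygen should take the equatorial site, away from the syn-axial H-1 and H-5, which places the hydroxyl cis to the C10 methyl as in the target. The step needs chemoselective HAT to the 1,1-disubstituted alkene, which is secured because the only other alkene is the electron-poor trisubstituted enone, a poor HAT acceptor that the C4 radical cannot reach (attack at C7 or C9 would form a four-membered ring). C4 itself is not stereogenic, so no selectivity is needed there.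

Step 7
Reactants: 11 the bicyclic hydroxy ketal
Product: 12 3-O-tert-butyldimethylsilyl ether of 11
Conditions: TBSOTf, 2,6-lutidine, CH2Cl2, 0 °C
Reagents that add atoms: tert-butyldimethylsilyl triflate, CC(C)(C)[Si](C)(C)OS(=O)(=O)C(F)(F)F
Why: Silylation of the hindered secondary alcohol with a silyl triflate protects O-3 against the organolithium of step 12 and the chromium oxidant of step 13.

Step 8
Reactants: 13 tert-butyl(but-3-yn-1-yloxy)dimethylsilane
Product: 16 (2E)-5-[(tert-butyldimethylsilyl)oxy]-3-methylpent-2-en-1-ol, via alkenyl(dimethyl)alane 14 (not isolated), via lithium butyl alanate 15 (not isolated)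
Conditions: AlMe3, Cp2ZrCl2 (cat.), CH2Cl2, 0 °C → rt; then n-BuLi, THF, −78 °C; (CH2O)n, → rt
Reagents that add atoms: trimethylaluminium, C[Al](C)C; formaldehyde (as paraformaldehyde), C=O
Why: Negishi zirconium-catalysed carboalumination adds CH3–Al syn across the terminal alkyne with methyl on the internal carbon, and hydroxymethylation of the alanate with retention should give the E trisubstituted allylic alcohol (C13=C14 geometry of the target).

Step 9
Reactants: 16 the allylic alcohol
Product: 17 tert-butyldimethyl{[(3E)-3-methyl-5-(triisopropylsilyloxy)pent-3-en-1-yl]oxy}silane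
Conditions: TIPSCl, imidazole, DMF, rt
Reagents that add atoms: triisopropylsilyl chloride, CC(C)[Si](Cl)(C(C)C)C(C)C
Why: Standard silylation of the primary allylic alcohol installs the robust O-15 protecting group.

Step 10
Reactants: 17 the bis-silyl ether
Product: 18 (3E)-3-methyl-5-[(triisopropylsilyl)oxy]pent-3-en-1-ol
Conditions: CSA (cat.), MeOH/CH2Cl2, 0 °C
Reagents that add atoms: none
Why: Acid-catalysed methanolysis should remove the less hindered primary TBS ether selectively, while the bulkier triisopropylsilyl ether stays.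

Step 11
Reactants: 18 the homoallylic alcohol
Product: 19 {[(2E)-5-iodo-3-methylpent-2-en-1-yl]oxy}triisopropylsilane
Conditions: I2, PPh3, imidazole, CH2Cl2, 0 °C
Reagents that add atoms: iodine, [I][I]
Why: Appel-type iodination of the primary alcohol proceeds by SN2 displacement of the oxyphosphonium group and leaves the alkene geometry untouched.

Step 12
Reactants: 12 the silyl-protected enone; 19 the side-chain iodide
Product: 21 9-hydroxy adduct (tertiary allylic alcohol carrying the C11–C16 chain on C9; C9 configuration not assigned), via alkyllithium 20 (not isolated)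
Conditions: 19, t-BuLi (2.1 equiv), Et2O/pentane, −78 °C; then 12, −78 → −30 °C; aq. NH4Cl
Reagents that add atoms: none
Why: Iodine–lithium exchange followed by 1,2-addition of the primary alkyllithium to the hindered enone carbonyl, which has no α′-hydrogen; the configuration of the new carbinol is irrelevant because C9 becomes sp2 in step 13.

Step 13
Reactants: 21 the tertiary allylic alcohol
Product: 22 8(9)-en-7-one (3-OTBS, 2,2-dimethoxy, 15-OTIPS; side chain on C9)
Conditions: pyridinium chlorochromate [C5H5NH][CrO3Cl], 4 Å MS, CH2Cl2, rt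
Reagents that add atoms: pyridinium chlorochromate, [O-][Cr](=O)(=O)Cl.c1cc[nH+]cc1
Why: Babler–Dauben oxidative 1,3-transposition: the tertiary allylic chromate ester of hexavalent chromium undergoes a [3,3] shift to C7 and is oxidised there, which should give the transposed enone with the side chain on the β-carbon C9.

Step 14
Reactants: 22 the transposed enone
Product: 24 C7–C8 enol triflate with H-9 trans to the C10 methyl, via lithium enolate 23 (not isolated)
Conditions: Li (2.2 equiv), NH3(l)/THF, −78 °C; NH3 removed; PhNTf2, THF, −78 °C → rt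
Reagents that add atoms: N-phenylbis(trifluoromethanesulfonimide), O=S(=O)(N(c1ccccc1)S(=O)(=O)C(F)(F)F)C(F)(F)F
Why: Dissolving-metal (Birch-type) enone reduction protonates the β-carbon C9 axially, anti to the axial C10 methyl, which should give H-9 trans to that methyl with the side chain equatorial (also the more stable arrangement), and the regiodefined lithium enolate is trapped on oxygen as the enol triflate.

Step 15
Reactants: 24 the enol triflate
Product: 25 3-OTBS, 15-OTIPS, 2,2-dimethoxy-labda-7,13E-diene
Conditions: Pd(OAc)2 (cat.), PPh3, HCO2H, n-Bu3N, DMF, 60 °C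
Reagents that add atoms: none
Why: Palladium-catalysed formate reduction of the enol triflate (oxidative addition to zerovalent palladium, formate exchange, decarboxylation, reductive elimination) replaces OTf by H with the alkene fixed at C7–C8 and no stereocentre touched.

Step 16
Reactants: 25 the bis-silyl ether
Product: 26 2,2-dimethoxy-labda-7,13E-diene-3,15-diol
Conditions: Bu4NF, THF, rt → 50 °C
Reagents that add atoms: none
Why: Fluoride-mediated desilylation cleaves both silyl ethers while the ketal and the alkenes are inert.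

Step 17
Reactants: 26 the diol
Product: 27 3-hydroxy-2,2-dimethoxy-labda-7,13E-dien-15-yl acetate
Conditions: Ac2O (1.1 equiv), pyridine, CH2Cl2, 0 °C
Reagents that add atoms: acetic anhydride, CC(=O)OC(C)=O
Why: Acetylation should be selective for the primary allylic alcohol, because the secondary C3 hydroxyl between the gem-dimethyl carbon and the ketal carbon is too hindered to react under these conditions.

Step 18
Reactants: 27 the ketal acetate
Product: 28 the target, (2E)-5-[(1R,4aS,6S,8aS)-6-hydroxy-2,5,5,8a-tetramethyl-7-oxo-1,4,4a,5,6,7,8,8a-octahydronaphthalen-1-yl]-3-methylpent-2-en-1-yl acetate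
Conditions: TsOH·H2O (cat.), acetone/H2O, 35 °C
Reagents that add atoms: water, O
Why: Acid-catalysed ketal hydrolysis releases the C2 ketone last, under conditions that should be too mild to isomerise the base-sensitive α-ketol, epimerise C3 or ionise the allylic acetate.

**Compound list**
1 | (S)-(+)-carvone, (5S)-2-methyl-5-(prop-1-en-2-yl)cyclohex-2-en-1-one | CC1=CC[C@@H](CC1=O)C(C)=C | starting material
2 | lithium dienolate of carvone (not isolated) | CC1=CC[C@@H](C=C1O[Li])C(C)=C | intermediate
3 | trans-6-methylcarvone, (5S,6R)-2,6-dimethyl-5-(prop-1-en-2-yl)cyclohex-2-en-1-one | CC1=CC[C@@H]([C@@H](C)C1=O)C(C)=C | intermediate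
4 | 2-methoxypropene | COC(C)=C | starting material
5 | 2-methoxyallyl bromide (3-bromo-2-methoxyprop-1-ene) | COC(=C)CBr | intermediate
6 | lithium enolate of 6-methylcarvone (not isolated) | CC1=CC[C@@H](C(C)=C1O[Li])C(C)=C | intermediate
7 | (5R,6R)-6-(2-methoxyprop-2-en-1-yl)-2,6-dimethyl-5-(prop-1-en-2-yl)cyclohex-2-en-1-one (C10 methyl cis, arm trans to isopropenyl) | CC1=CC[C@@H]([C@@](C)(CC(OC)=C)C1=O)C(C)=C | intermediate
8 | methoxy-oxirane from 7 (both epimers at the oxirane carbon; not isolated) | CC1=CC[C@@H]([C@@](C)(CC2(OC)CO2)C1=O)C(C)=C | intermediate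
9 | (5R,6R)-6-(3-hydroxy-2,2-dimethoxypropyl)-2,6-dimethyl-5-(prop-1-en-2-yl)cyclohex-2-en-1-one | CC1=CC[C@@H]([C@@](C)(CC(OC)(OC)CO)C1=O)C(C)=C | intermediate
10 | (5R,6R)-6-(2,2-dimethoxy-3-oxopropyl)-2,6-dimethyl-5-(prop-1-en-2-yl)cyclohex-2-en-1-one | CC1=CC[C@@H]([C@@](C)(CC(OC)(OC)C=O)C1=O)C(C)=C | intermediate
11 | 3-hydroxy-2,2-dimethoxy-11-nordrim-7-en-9-one (trans-fused; 3-OH cis to C10 methyl; H-5 trans to C10 methyl) | CC1=CC[C@@H]2C(C)(C)[C@H](O)C(OC)(OC)C[C@@]2(C)C1=O | intermediate
12 | 3-O-TBS ether of 11 | CC1=CC[C@@H]2C(C)(C)[C@H](O[Si](C)(C)C(C)(C)C)C(OC)(OC)C[C@@]2(C)C1=O | intermediate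
13 | tert-butyl(but-3-yn-1-yloxy)dimethylsilane | C#CCCO[Si](C)(C)C(C)(C)C | starting material
14 | (E)-alkenyl(dimethyl)alane from 13 (not isolated) | C[Al](C)/C=C(\C)CCO[Si](C)(C)C(C)(C)C | intermediate
15 | lithium butyl alanate from 14 (not isolated) | [Li+].CCCC[Al-](C)(C)/C=C(\C)CCO[Si](C)(C)C(C)(C)C | intermediate
16 | (2E)-5-[(tert-butyldimethylsilyl)oxy]-3-methylpent-2-en-1-ol | OC/C=C(\C)CCO[Si](C)(C)C(C)(C)C | intermediate
17 | tert-butyldimethyl{[(3E)-3-methyl-5-(triisopropylsilyloxy)pent-3-en-1-yl]oxy}silane | CC(C)[Si](OC/C=C(\C)CCO[Si](C)(C)C(C)(C)C)(C(C)C)C(C)C | intermediate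
18 | (3E)-3-methyl-5-[(triisopropylsilyl)oxy]pent-3-en-1-ol | CC(C)[Si](OC/C=C(\C)CCO)(C(C)C)C(C)C | intermediate
19 | {[(2E)-5-iodo-3-methylpent-2-en-1-yl]oxy}triisopropylsilane | CC(C)[Si](OC/C=C(\C)CCI)(C(C)C)C(C)C | intermediate
20 | (E)-alkyllithium from 19 (not isolated) | [Li]CC/C(C)=C/CO[Si](C(C)C)(C(C)C)C(C)C | intermediate
21 | 9-hydroxy adduct of 12 and 20 (tertiary allylic alcohol; C9 unassigned) | CC1=CC[C@@H]2C(C)(C)[C@H](O[Si](C)(C)C(C)(C)C)C(OC)(OC)C[C@@]2(C)C1(O)CC/C(C)=C/CO[Si](C(C)C)(C(C)C)C(C)C | intermediate
22 | 3-OTBS-2,2-dimethoxy-15-OTIPS-labda-8(9),13E-dien-7-one | O=C1C[C@@H]2C(C)(C)[C@H](O[Si](C)(C)C(C)(C)C)C(OC)(OC)C[C@@]2(C)C(CC/C(C)=C/CO[Si](C(C)C)(C(C)C)C(C)C)=C1C | intermediate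
23 | lithium C7–C8 enolate from 22 (H-9 trans to C10 methyl; not isolated) | CC(C)[Si](OC/C=C(\C)CC[C@@H]1C(C)=C(O[Li])C[C@@H]2C(C)(C)[C@H](O[Si](C)(C)C(C)(C)C)C(OC)(OC)C[C@@]12C)(C(C)C)C(C)C | intermediate
24 | C7 enol triflate (7-OTf, 7,8-ene) | CC(C)[Si](OC/C=C(\C)CC[C@@H]1C(C)=C(OS(=O)(=O)C(F)(F)F)C[C@@H]2C(C)(C)[C@H](O[Si](C)(C)C(C)(C)C)C(OC)(OC)C[C@@]12C)(C(C)C)C(C)C | intermediate
25 | 3-OTBS-15-OTIPS-2,2-dimethoxy-labda-7,13E-diene | CC(C)[Si](OC/C=C(\C)CC[C@@H]1C(C)=CC[C@@H]2C(C)(C)[C@H](O[Si](C)(C)C(C)(C)C)C(OC)(OC)C[C@@]12C)(C(C)C)C(C)C | intermediate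
26 | 2,2-dimethoxy-labda-7,13E-diene-3,15-diol | OC/C=C(\C)CC[C@@H]1C(C)=CC[C@@H]2C(C)(C)[C@H](O)C(OC)(OC)C[C@@]12C | intermediate
27 | 3-hydroxy-2,2-dimethoxy-labda-7,13E-dien-15-yl acetate | CC(=O)OC/C=C(\C)CC[C@@H]1C(C)=CC[C@@H]2C(C)(C)[C@H](O)C(OC)(OC)C[C@@]12C | intermediate
28 | 3-hydroxy-2-oxo-labda-7,13E-dien-15-yl acetate (ent series; 3-OH and C10 methyl on one face, H-5 and H-9 on the other) | CC(=O)OC/C=C(\C)CC[C@@H]1C(C)=CC[C@@H]2C(C)(C)[C@H](O)C(=O)C[C@@]12C | target

**Step count**
Total: 18 steps. Longest linear sequence: 13 steps from (S)-carvone (steps 1, 3, 4, 5, 6, 7, 12, 13, 14, 15, 16, 17, 18).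

**Steps most likely to fail**

Step 6 (ring closure). The O-centred radical formed on addition to the aldehyde may fragment toward the ketal carbon (formyl transfer) instead of being reduced. The aldehyde or the isopropenyl group may be reduced before cyclisation. The facial bias at C3 may be lower than the chair model predicts. The fallback sets out from 10 and comes back at 11. The aldehyde is homologated with dimethyl (1-diazo-2-oxopropyl)phosphonate and K2CO3 in MeOH (Ohira–Bestmann) to the terminal alkyne (5R,6R)-6-(2,2-dimethoxybut-3-yn-1-yl)-2,6-dimethyl-5-(prop-1-en-2-yl)cyclohex-2-en-1-one F1. The same Fe(acac)3/PhSiH3 initiation then closes ring A by 6-exo-dig addition of the C4 radical to the alkyne carbon C3; a carbon-centred vinyl radical results, so the addition is irreversible and nothing can fragment. This should give 2,2-dimethoxy-3-methylene-11-nordrim-7-en-9-one F2. Ozonolysis (O3, CH2Cl2/MeOH, −78 °C; Me2S) of the isolated 1,1-disubstituted alkene, which reacts much faster than the enone, gives 2,2-dimethoxy-11-nordrim-7-ene-3,9-dione F3. NaBH4 in MeOH at −40 °C should reduce the activated α,α-dimethoxy ketone in preference to the conjugated, doubly flanked C9 carbonyl; hydride enters axially and returns 11 with the equatorial hydroxyl. In this variant the oxygen is introduced after ring closure and C3 is set by hydride delivery.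

Step 14 (enone reduction and triflation). Electron transfer may also cleave the allylic C15–O silyl ether, the hindered enolate may be triflated incompletely, or C9 may be protonated from the wrong face. The fallback sets out from 22 and comes back at 25. Luche reduction (NaBH4, CeCl3·7H2O, MeOH, −78 °C; axial hydride) gives the allylic alcohol with the 7-hydroxyl cis to the C10 methyl, 3-OTBS-2,2-dimethoxy-15-OTIPS-labda-8(9),13E-dien-7-ol F4. Reductive 1,3-transposition through the allylic diazene follows: Mitsunobu reaction with 2-nitrobenzenesulfonylhydrazide (PPh3, DEAD, THF, −30 °C → rt) inverts C7, sulfinic acid is lost, and the diazene loses N2 in a sigmatropic step that delivers hydrogen to C9 on the face of the C7–N bond, trans to the C10 methyl. This moves the alkene to C7–C8 and gives 25 directly, with no dissolving metal and no triflate.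

Step 3 (quaternary centre). The labile allylic bromide may decompose or alkylate on oxygen before C-alkylation is complete. The fallback sets out from 3 and comes back at 7. The lithium enolate of 3 is alkylated with allyl bromide, which follows the same facial preference, to (5R,6R)-6-allyl-2,6-dimethyl-5-(prop-1-en-2-yl)cyclohex-2-en-1-one F5. Wacker–Tsuji oxidation (PdCl2, CuCl, O2, DMF/H2O), selective for the monosubstituted alkene, gives the methyl ketone (5R,6R)-2,6-dimethyl-6-(2-oxopropyl)-5-(prop-1-en-2-yl)cyclohex-2-en-1-one F6. Ketalisation of the unhindered ketone (HC(OMe)3, TsOH, MeOH) gives (5R,6R)-6-(2,2-dimethoxypropyl)-2,6-dimethyl-5-(prop-1-en-2-yl)cyclohex-2-en-1-one F7. Elimination of methanol toward the methyl group (TMSOTf, iPr2NEt, CH2Cl2, −20 °C) returns enol ether 7.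

Further compounds
F1 | step 6 | (5R,6R)-6-(2,2-dimethoxybut-3-yn-1-yl)-2,6-dimethyl-5-(prop-1-en-2-yl)cyclohex-2-en-1-one | CC1=CC[C@@H]([C@@](C)(CC(OC)(OC)C#C)C1=O)C(C)=C
F2 | step 6 | 2,2-dimethoxy-3-methylene-11-nordrim-7-en-9-one | CC1=CC[C@@H]2C(C)(C)C(=C)C(OC)(OC)C[C@@]2(C)C1=O
F3 | step 6 | 2,2-dimethoxy-11-nordrim-7-ene-3,9-dione | CC1=CC[C@@H]2C(C)(C)C(=O)C(OC)(OC)C[C@@]2(C)C1=O
F4 | step 14 | 3-OTBS-2,2-dimethoxy-15-OTIPS-labda-8(9),13E-dien-7-ol (7-OH cis to C10 methyl) | O[C@@H]1C[C@@H]2C(C)(C)[C@H](O[Si](C)(C)C(C)(C)C)C(OC)(OC)C[C@@]2(C)C(CC/C(C)=C/CO[Si](C(C)C)(C(C)C)C(C)C)=C1C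
F5 | step 3 | (5R,6R)-6-allyl-2,6-dimethyl-5-(prop-1-en-2-yl)cyclohex-2-en-1-one | CC1=CC[C@@H]([C@@](C)(CC=C)C1=O)C(C)=C
F6 | step 3 | (5R,6R)-2,6-dimethyl-6-(2-oxopropyl)-5-(prop-1-en-2-yl)cyclohex-2-en-1-one | CC1=CC[C@@H]([C@@](C)(CC(C)=O)C1=O)C(C)=C
F7 | step 3 | (5R,6R)-6-(2,2-dimethoxypropyl)-2,6-dimethyl-5-(prop-1-en-2-yl)cyclohex-2-en-1-one | CC1=CC[C@@H]([C@@](C)(CC(C)(OC)OC)C1=O)C(C)=C
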